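**Retrosynthetic overview**

1. Serpyllin comes from the 5-hydroxyflavanone by dehydrogenation; the flavanone comes from a cis-flavan-4,5-diol whose C4 oxygen is carried as a silyl ether.
2. Key disconnection C4a–C5: ring A has the C5 hydroxyl para to the C8 methoxyl, the C7 methoxyl beside C8 and hydrogen at C6. These four carbons are the ring of a 3,4-dimethoxycyclobutenone that carries the dihydropyran (future C8a=C4a) on its methoxylated sp3 carbon.
3. The cyclobutenone comes from a C6-lithiated dihydropyran and methyl semisquarate (two steps from dimethyl squarate), with O-methylation in the flask. The lithium reagent is made by tin–lithium exchange, not by deprotonation, because the benzylic C2–H and the anisole-type ring positions would compete for the base.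
4. The C6 stannane comes from the lactone-derived ketene acetal phosphate; the lactone comes from the cyclic enol ether; ring C comes from a hetero-Diels–Alder reaction of 2,3,4-trimethoxybenzaldehyde with a 1-methoxy-3-silyloxydiene, and a Luche reduction fixes cis C2/C4.
5. Ring order: B (bought) → C (step 1) → four-membered ring attached (step 9) → A (step 10).

Key step: step 10

Remark: the target is achiral. All intermediates with stereocentres are racemic, and "cis" gives only the relative configuration at C2/C4, which is erased in steps 12 and 13.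

**Route**

Step 1
Reactants: 1 2,3,4-trimethoxybenzaldehyde; 2 (E)-1-methoxy-3-(trimethylsilyloxy)buta-1,3-diene
Product: 4 2-(2,3,4-trimethoxyphenyl)-2,3-dihydro-4H-pyran-4-one (racemic), via cycloadduct 3 (not isolated)
Conditions: ZnCl2, THF, rt; then CF3CO2H (cat.), CH2Cl2, 0 °C
Reagents that add atoms: none
Why: Lewis-acid-promoted hetero-Diels–Alder reaction of an aryl aldehyde with an electron-rich 1-alkoxy-3-silyloxydiene (ZnCl2 can chelate the aldehyde oxygen and the 2-methoxyl), followed by acid cleavage of the silyl enol ether and β-elimination of methanol from cycloadduct 3; the C2 stereocentre forms as a racemate.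

Step 2
Reactants: 4 2-(2,3,4-trimethoxyphenyl)-2,3-dihydro-4H-pyran-4-one
Product: 5 cis-2-(2,3,4-trimethoxyphenyl)-3,4-dihydro-2H-pyran-4-ol (racemic)
Conditions: NaBH4, CeCl3·7H2O, MeOH, –78 °C
Reagents that add atoms: none
Why: Luche 1,2-reduction of the enone; hydride adds axially to the half-chair that holds the aryl group pseudo-equatorial, so the new C4 hydroxyl should come out cis to the C2 aryl group (substrate control).

Step 3
Reactants: 5 cis-2-(2,3,4-trimethoxyphenyl)-3,4-dihydro-2H-pyran-4-ol
Product: 6 cis-4-(tert-butyldimethylsilyloxy)-2-(2,3,4-trimethoxyphenyl)-3,4-dihydro-2H-pyran (racemic)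
Conditions: TBSCl, imidazole, DMF, rt
Reagents that add atoms: tert-butyldimethylsilyl chloride, CC(C)(C)[Si](C)(C)Cl
Why: Imidazole-promoted silylation of a secondary allylic alcohol under basic conditions, which avoids acid-induced allylic rearrangement of this enol ether; no stereocentre is touched.

Step 4
Reactants: 6 cis-4-(tert-butyldimethylsilyloxy)-2-(2,3,4-trimethoxyphenyl)-3,4-dihydro-2H-pyran
Product: 7 cis-4-(tert-butyldimethylsilyloxy)-6-(2,3,4-trimethoxyphenyl)tetrahydro-2H-pyran-2-one (racemic)
Conditions: pyridinium chlorochromate C5H5NH[CrO3Cl], 4 Å molecular sieves, CH2Cl2, rt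
Reagents that add atoms: pyridinium chlorochromate, [O-][Cr](=O)(=O)Cl.c1cc[nH+]cc1
Why: Chlorochromate oxidation of a cyclic enol ether to the δ-lactone, as known for 3-O-protected glycals (protonation at C5, chromate ester at the oxocarbenium carbon C6, then oxidation); the silyloxy group is a poor leaving group, so no allylic transposition is expected and C2/C4 stay as set.

Step 5
Reactants: 7 cis-4-(tert-butyldimethylsilyloxy)-6-(2,3,4-trimethoxyphenyl)tetrahydro-2H-pyran-2-one
Product: 9 cis-4-(tert-butyldimethylsilyloxy)-2-(2,3,4-trimethoxyphenyl)-3,4-dihydro-2H-pyran-6-yl diphenyl phosphate (racemic), via potassium enolate 8 (not isolated)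
Conditions: KN(SiMe3)2, (PhO)2P(O)Cl, HMPA, THF, –78 °C (base added to lactone plus chlorophosphate)
Reagents that add atoms: diphenyl chlorophosphate, O=P(Cl)(Oc1ccccc1)Oc1ccccc1
Why: Kinetic enolisation of the lactone and O-phosphorylation to the cyclic ketene acetal phosphate; enolate 8 is trapped as it forms, and β-loss of silanolate is further slowed because the equatorial C4–O bond lies near the nodal plane of the enolate.

Step 6
Reactants: 9 cis-4-(tert-butyldimethylsilyloxy)-2-(2,3,4-trimethoxyphenyl)-3,4-dihydro-2H-pyran-6-yl diphenyl phosphate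
Product: 10 [cis-4-(tert-butyldimethylsilyloxy)-2-(2,3,4-trimethoxyphenyl)-3,4-dihydro-2H-pyran-6-yl]trimethylstannane (racemic)
Conditions: Me3SnSnMe3, Pd(PPh3)4 (cat.), LiCl, THF, reflux
Reagents that add atoms: hexamethylditin, C[Sn](C)(C)[Sn](C)(C)C
Why: Palladium-catalysed stannylation of a ketene acetal phosphate with a distannane (oxidative addition of zerovalent palladium into the C–O bond, Sn–Sn transmetalation, reductive elimination), which places the metal at C6 without any deprotonation.

Step 7
Reactants: 11 dimethyl squarate (3,4-dimethoxycyclobut-3-ene-1,2-dione)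
Product: 12 4-hydroxy-2,3-dimethoxycyclobut-2-en-1-one (racemic)
Conditions: LiAlH(OtBu)3, THF, –78 °C; aqueous work-up
Reagents that add atoms: none
Why: 1,2-Reduction of one squarate carbonyl by a bulky one-hydride aluminate at low temperature; it should stop at the mono-adduct because the remaining carbonyl is a deactivated vinylogous ester, and the new carbinol centre is removed in step 8.

Step 8
Reactants: 12 4-hydroxy-2,3-dimethoxycyclobut-2-en-1-one
Product: 13 3-methoxycyclobut-3-ene-1,2-dione (methyl semisquarate)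
Conditions: conc. aqueous HCl (cat.), CH2Cl2, rt; used without storage
Reagents that add atoms: water, O
Why: Acid-catalysed hydrolytic 1,3-transposition used for squarate adducts: ionisation of the C4 hydroxyl assisted by the C2 methoxyl through the ring double bond, return of water at C2 and loss of methanol give the cyclobutenedione.

Step 9
Reactants: 10 [cis-4-(tert-butyldimethylsilyloxy)-2-(2,3,4-trimethoxyphenyl)-3,4-dihydro-2H-pyran-6-yl]trimethylstannane; 13 3-methoxycyclobut-3-ene-1,2-dione
Product: 16 4-[cis-4-(tert-butyldimethylsilyloxy)-2-(2,3,4-trimethoxyphenyl)-3,4-dihydro-2H-pyran-6-yl]-3,4-dimethoxycyclobut-2-en-1-one (racemic; both epimers at the cyclobutenone carbon), via vinyllithium 14 (not isolated), via lithium alkoxide 15 (not isolated)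
Conditions: MeLi (slight deficit), THF, –78 °C; cannulated into 13, THF, –78 °C; then MeOTf, –78 to 0 °C
Reagents that add atoms: methyl trifluoromethanesulfonate, COS(=O)(=O)C(F)(F)F
Why: Tin–lithium exchange gives α-alkoxyvinyllithium 14 regiospecifically, which adds 1,2 to the more electrophilic carbonyl of 13 (the one next to the methoxy-bearing carbon; the other is a vinylogous ester carbonyl), the known site selectivity of organolithium additions to 3-alkoxycyclobutenediones, and alkoxide 15 is O-methylated by MeOTf; the new quaternary centre forms without control and both epimers serve.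

Step 10
Reactants: 16 4-[cis-4-(tert-butyldimethylsilyloxy)-2-(2,3,4-trimethoxyphenyl)-3,4-dihydro-2H-pyran-6-yl]-3,4-dimethoxycyclobut-2-en-1-one
Product: 19 cis-4-(tert-butyldimethylsilyloxy)-7,8-dimethoxy-2-(2,3,4-trimethoxyphenyl)chroman-5-ol (racemic), via dienylketene 17 (not isolated), via cyclohexadienone 18 (not isolated)
Conditions: degassed toluene, 110 °C, under argon
Reagents that add atoms: none
Why: Heating opens the cyclobutenone C1–C4 bond in a conrotatory 4π process to (Z)-dienylketene 17, whose ketene carbon then bonds to pyran C5 (new C4a–C5 bond) by 6π electrocyclisation, and dienone 18 enolises to the phenol. The closest known reaction type is the Moore ring expansion of 4-alkenyl-4-alkoxycyclobutenones, including adducts of lithiated cyclic enol ethers with cyclobutenediones. Ring A, a six-membered carbocycle, closes by disrotatory 6π electrocyclisation of the ketene C=C, the former C3=C4 bond and the pyran C5=C6 bond, fused onto ring C. No stereocentre is created that survives: C4a is sp3 only in 18, C2 and C4 are untouched so the cis relation from step 2 is kept, and both epimers of 16 converge. The step needs torquoselectivity (the donor methoxyl on the sp3 carbon turns outward, putting the alkenyl group inward), which the 4-methoxyl secures, while the ring A pattern is fixed by the connectivity of 16 (C1→C5, C2→C6, C3→C7, C4→C8). Enolisation of 18 to the aromatic ring is expected to outrun β-loss of silanol from C4.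

Step 11
Reactants: 19 cis-4-(tert-butyldimethylsilyloxy)-7,8-dimethoxy-2-(2,3,4-trimethoxyphenyl)chroman-5-ol
Product: 20 cis-7,8-dimethoxy-2-(2,3,4-trimethoxyphenyl)chroman-4,5-diol (racemic)
Conditions: Bu4NF, AcOH, THF, 0 °C to rt
Reagents that add atoms: none
Why: Fluoride cleavage of the silyl ether, buffered with acetic acid so that neither a phenoxide nor an acid drives loss of the benzylic oxygen from this electron-rich o-hydroxybenzyl system; both stereocentres are retained.

Step 12
Reactants: 20 cis-7,8-dimethoxy-2-(2,3,4-trimethoxyphenyl)chroman-4,5-diol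
Product: 21 5-hydroxy-7,8-dimethoxy-2-(2,3,4-trimethoxyphenyl)chroman-4-one (racemic)
Conditions: activated MnO2 (excess), CH2Cl2, rt
Reagents that add atoms: none
Why: MnO2 oxidation of a benzylic alcohol activated by the electron-rich ring A under neutral heterogeneous conditions, giving a ketone stabilised by the hydrogen bond to the C5 hydroxyl; the C4 stereocentre is removed and C2 stays racemic.

Step 13
Reactants: 21 5-hydroxy-7,8-dimethoxy-2-(2,3,4-trimethoxyphenyl)chroman-4-one
Product: 22 serpyllin (5-hydroxy-7,8-dimethoxy-2-(2,3,4-trimethoxyphenyl)-4H-chromen-4-one)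
Conditions: I2 (cat.), DMSO, 130 °C
Reagents that add atoms: none
Why: Iodine-catalysed dehydrogenation of a flavanone in dimethyl sulfoxide (α-iodination of the enol at C3, loss of HI to the 2,3-double bond, reoxidation of HI by the sulfoxide), which removes the last stereocentre and gives the achiral flavone.

**Compound list**

1 | 2,3,4-trimethoxybenzaldehyde | COc1ccc(C=O)c(OC)c1OC | starting material
2 | (E)-1-methoxy-3-(trimethylsilyloxy)buta-1,3-diene | CO/C=C/C(=C)O[Si](C)(C)C | starting material
3 | 2-methoxy-6-(2,3,4-trimethoxyphenyl)-4-(trimethylsilyloxy)-5,6-dihydro-2H-pyran (cycloadduct, racemic, not isolated) | COC1C=C(O[Si](C)(C)C)CC(c2ccc(OC)c(OC)c2OC)O1 | intermediate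
4 | 2-(2,3,4-trimethoxyphenyl)-2,3-dihydro-4H-pyran-4-one (racemic) | O=C1C=COC(c2ccc(OC)c(OC)c2OC)C1 | intermediate
5 | cis-2-(2,3,4-trimethoxyphenyl)-3,4-dihydro-2H-pyran-4-ol (racemic) | C1=C[C@@H](O)C[C@@H](c2ccc(OC)c(OC)c2OC)O1 | intermediate
6 | cis-4-(tert-butyldimethylsilyloxy)-2-(2,3,4-trimethoxyphenyl)-3,4-dihydro-2H-pyran (racemic) | C1=C[C@@H](O[Si](C)(C)C(C)(C)C)C[C@@H](c2ccc(OC)c(OC)c2OC)O1 | intermediate
7 | cis-4-(tert-butyldimethylsilyloxy)-6-(2,3,4-trimethoxyphenyl)tetrahydro-2H-pyran-2-one (racemic) | O=C1C[C@@H](O[Si](C)(C)C(C)(C)C)C[C@@H](c2ccc(OC)c(OC)c2OC)O1 | intermediate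
8 | potassium enolate of lactone 7 (not isolated) | [K+].[O-]C1=C[C@@H](O[Si](C)(C)C(C)(C)C)C[C@@H](c2ccc(OC)c(OC)c2OC)O1 | intermediate
9 | cis-4-(tert-butyldimethylsilyloxy)-2-(2,3,4-trimethoxyphenyl)-3,4-dihydro-2H-pyran-6-yl diphenyl phosphate (racemic) | O=P(Oc1ccccc1)(Oc1ccccc1)OC1=C[C@@H](O[Si](C)(C)C(C)(C)C)C[C@@H](c2ccc(OC)c(OC)c2OC)O1 | intermediate
10 | [cis-4-(tert-butyldimethylsilyloxy)-2-(2,3,4-trimethoxyphenyl)-3,4-dihydro-2H-pyran-6-yl]trimethylstannane (racemic) | C[Sn](C)(C)C1=C[C@@H](O[Si](C)(C)C(C)(C)C)C[C@@H](c2ccc(OC)c(OC)c2OC)O1 | intermediate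
11 | dimethyl squarate | COC1=C(OC)C(=O)C1=O | starting material
12 | 4-hydroxy-2,3-dimethoxycyclobut-2-en-1-one (racemic) | COC1=C(OC)C(O)C1=O | intermediate
13 | 3-methoxycyclobut-3-ene-1,2-dione (methyl semisquarate) | COC1=CC(=O)C1=O | intermediate
14 | cis-4-(tert-butyldimethylsilyloxy)-6-lithio-2-(2,3,4-trimethoxyphenyl)-3,4-dihydro-2H-pyran (not isolated) | [Li]C1=C[C@@H](O[Si](C)(C)C(C)(C)C)C[C@@H](c2ccc(OC)c(OC)c2OC)O1 | intermediate
15 | lithium alkoxide of the 4-hydroxy-3-methoxy-4-(dihydropyranyl)cyclobutenone adduct (not isolated) | [Li+].[O-]C1(C2=C[C@@H](O[Si](C)(C)C(C)(C)C)C[C@@H](c3ccc(OC)c(OC)c3OC)O2)C(OC)=CC1=O | intermediate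
16 | 4-[cis-4-(tert-butyldimethylsilyloxy)-2-(2,3,4-trimethoxyphenyl)-3,4-dihydro-2H-pyran-6-yl]-3,4-dimethoxycyclobut-2-en-1-one (racemic, both epimers at the cyclobutenone carbon) | COC1=CC(=O)C1(OC)C2=C[C@@H](O[Si](C)(C)C(C)(C)C)C[C@@H](c3ccc(OC)c(OC)c3OC)O2 | intermediate
17 | (Z)-3,4-dimethoxy-4-(dihydropyran-6-yl)buta-1,3-dien-1-one, the dienylketene (not isolated) | O=C=C/C(OC)=C(/OC)C1=C[C@@H](O[Si](C)(C)C(C)(C)C)C[C@@H](c2ccc(OC)c(OC)c2OC)O1 | intermediate
18 | cis-4-(tert-butyldimethylsilyloxy)-7,8-dimethoxy-2-(2,3,4-trimethoxyphenyl)-2,3,4,4a-tetrahydro-5H-chromen-5-one (not isolated) | COC1=CC(=O)C2C(=C1OC)O[C@H](c1ccc(OC)c(OC)c1OC)C[C@@H]2O[Si](C)(C)C(C)(C)C | intermediate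
19 | cis-4-(tert-butyldimethylsilyloxy)-7,8-dimethoxy-2-(2,3,4-trimethoxyphenyl)chroman-5-ol (racemic) | COc1cc(O)c2c(c1OC)O[C@H](c3ccc(OC)c(OC)c3OC)C[C@@H]2O[Si](C)(C)C(C)(C)C | intermediate
20 | cis-7,8-dimethoxy-2-(2,3,4-trimethoxyphenyl)chroman-4,5-diol (racemic) | COc1cc(O)c2c(c1OC)O[C@H](c3ccc(OC)c(OC)c3OC)C[C@@H]2O | intermediate
21 | 5-hydroxy-7,8-dimethoxy-2-(2,3,4-trimethoxyphenyl)chroman-4-one (racemic) | COc1cc(O)c2c(c1OC)OC(c3ccc(OC)c(OC)c3OC)CC2=O | intermediate
22 | serpyllin | COc1ccc(-c2cc(=O)c3c(O)cc(OC)c(OC)c3o2)c(OC)c1OC | target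

**Step count**

Total: 13 steps. Longest linear sequence: 11 steps (steps 1–6 and 9–13 from aldehyde 1); steps 7–8 form the two-step branch to the semisquarate.

**Steps most likely to fail**

Step 10 (key step). The risk is β-loss of silanol: from dienone 18, where C4a–H is acidic and the silyloxy group sits on C4, or from hot phenol 19 through an o-quinone methide. Either path would drain material towards a 2H-chromene. Closure next to the silyloxy-bearing carbon may also be slow enough for the ketene to oligomerise. Fallback: move the oxidation of C4 ahead of the ring expansion. Setting out from 16, buffered Bu4NF should give the allylic alcohol 4-[cis-4-hydroxy-2-(2,3,4-trimethoxyphenyl)-3,4-dihydro-2H-pyran-6-yl]-3,4-dimethoxycyclobut-2-en-1-one F1. MnO2 should oxidise it to the vinylogous ester 3,4-dimethoxy-4-[4-oxo-2-(2,3,4-trimethoxyphenyl)-3,4-dihydro-2H-pyran-6-yl]cyclobut-2-en-1-one F2. Heating F2 in toluene runs the same 4π/6π sequence through the dienylketene F3 and the chroman-4,5-dione tautomer F4. F4 carries no leaving group and can only enolise, so it should give the chelated flavanone directly. The fallback comes back to the route at 21 and replaces steps 10–12.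

Step 5. The risk is β-elimination of silanolate from enolate 8 (to a 5,6-dihydropyran-2-one) competing with O-phosphorylation. Fallback: bypass the lactone. Setting out from 6, direct C6 deprotonation with t-BuLi (THF, –78 to 0 °C), the known C1 metalation of silylated glycal-type enol ethers, gives vinyllithium 14, which is quenched with Me3SnCl. Products of metalation at the benzylic C2–H or on the aryl ring are removed at the stannane stage, so step 9 still starts from regiochemically pure material. The fallback comes back at 10 and replaces steps 4–6.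

Step 9. The risk is loss of site selectivity on the semisquarate: attack at the vinylogous-ester carbonyl, conjugate addition at the unsubstituted ring carbon, or double addition. These would give the 6-methoxy-7-H isomer of ring A or no usable adduct. Sequences through the squarate adducts I considered lead to the regioisomeric cyclobutenone series, so ring A would then be taken from an aromatic building block. Setting out from 1, Claisen–Schmidt condensation (KOH, EtOH) with 2'-hydroxy-3',4',6'-trimethoxyacetophenone F5 gives the 2'-hydroxychalcone F6. I2/DMSO at 130 °C cyclises it through 5,7,8-trimethoxy-2-(2,3,4-trimethoxyphenyl)chroman-4-one F7 and dehydrogenates it to 5,7,8-trimethoxy-2-(2,3,4-trimethoxyphenyl)-4H-chromen-4-one F8. BCl3 (CH2Cl2, 0 °C) then cleaves only the C5 methyl ether, which is peri to the carbonyl. The fallback comes back to the route at 22.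

**Further compounds**

F1 | step 10 | 4-[cis-4-hydroxy-2-(2,3,4-trimethoxyphenyl)-3,4-dihydro-2H-pyran-6-yl]-3,4-dimethoxycyclobut-2-en-1-one | COC1=CC(=O)C1(OC)C2=C[C@@H](O)C[C@@H](c3ccc(OC)c(OC)c3OC)O2
F2 | step 10 | 3,4-dimethoxy-4-[4-oxo-2-(2,3,4-trimethoxyphenyl)-3,4-dihydro-2H-pyran-6-yl]cyclobut-2-en-1-one | COC1=CC(=O)C1(OC)C2=CC(=O)CC(c3ccc(OC)c(OC)c3OC)O2
F3 | step 10 | (Z)-3,4-dimethoxy-4-[4-oxo-2-(2,3,4-trimethoxyphenyl)-3,4-dihydro-2H-pyran-6-yl]buta-1,3-dien-1-one | O=C=C/C(OC)=C(/OC)C1=CC(=O)CC(c2ccc(OC)c(OC)c2OC)O1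
F4 | step 10 | 7,8-dimethoxy-2-(2,3,4-trimethoxyphenyl)-2,3-dihydro-4aH-chromene-4,5-dione | COC1=CC(=O)C2C(=C1OC)OC(c1ccc(OC)c(OC)c1OC)CC2=O
F0 | step 5 | none | none
F5 | step 9 | 2'-hydroxy-3',4',6'-trimethoxyacetophenone | CC(=O)c1c(O)c(OC)c(OC)cc1OC
F6 | step 9 | (E)-1-(2-hydroxy-3,4,6-trimethoxyphenyl)-3-(2,3,4-trimethoxyphenyl)prop-2-en-1-one | COc1ccc(/C=C/C(=O)c2c(O)c(OC)c(OC)cc2OC)c(OC)c1OC
F7 | step 9 | 5,7,8-trimethoxy-2-(2,3,4-trimethoxyphenyl)chroman-4-one | COc1ccc(C2CC(=O)c3c(OC)cc(OC)c(OC)c3O2)c(OC)c1OC
F8 | step 9 | 5,7,8-trimethoxy-2-(2,3,4-trimethoxyphenyl)-4H-chromen-4-one | COc1ccc(-c2cc(=O)c3c(OC)cc(OC)c(OC)c3o2)c(OC)c1OC
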